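**Retrosynthetic overview** (locants: hydrindane numbering with the ketone as C7; C1–C3 cyclopentane CH2 groups, C3a and C7a the methyl-bearing ring-fusion carbons, C4 ring CH2, C5=C6 the enone alkene)
1. Last bonds: two silyl ethers are removed; C5–CH2 is made by Stille coupling of a C5 trimethylstannyl enone (from the C5 enol triflate of the 5,7-dione) with the (E)-allylic bromide ArCH2CH=C(CH3)CH2Br, itself built from 4-methoxy-2-methylphenol by aromatic Claisen rearrangement and cross-metathesis.
2. Six-membered ring: C5–C6 by Dieckmann-type closure of a δ-keto ester; C6–C7 by addition of the alkyllithium from 3-methylbutane-1,3-diol to a cis-fused δ-lactone (C7 carbonyl, ring oxygen on C5).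
3. Feature that carries the strategy: the cyclopentane C7a–C1–C2–C3–C3a with vicinal quaternary carbons C7a (CH3, C7) and C3a (CH3, C4). It is the [3,3] product of the nine-membered lactone C7(=O)–O–C5–C4=C3a(CH3)–C3–C2–C1–C7a(CH3), so the C7a–C3a bond is made across that ring; the seco acid of the lactone has the carbon skeleton of nerol.
4. The lactone comes from neryl acetate: allylic oxidation of the (E)-methyl group, conjugate reduction, oxidation to the acid, deacetylation, lactonisation.
5. Ring order: nine-membered lactone, then cyclopentane (ring contraction, both quaternary centres), then a temporary δ-lactone, then the cyclohexane-1,3-dione/enone ring; the arene is carried in from its starting material.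

Key step: step 6

Assumption: the (S,S)-configured boron reagent is written for step 6; for a boat-shaped transannular array the sense of induction cannot be taken over from the chair-type acyclic cases, so it is to be assigned on the first run, and the (R,R)-reagent would replace it with no other change if the antipodal acid forms.

**Route**

Step 1
Reactants: 1 neryl acetate
Product: 3 (2Z,6E)-3,7-dimethyl-8-oxoocta-2,6-dien-1-yl acetate, via allylic alcohol 2 (not isolated)
Conditions: SeO2 (cat.), salicylic acid (cat.), t-BuOOH, CH2Cl2, rt; crude product then MnO2, CH2Cl2, rt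
Reagents that add atoms: tert-butyl hydroperoxide, CC(C)(C)OO (its oxygen is passed on through catalytic selenium dioxide, O=[Se]=O)
Why: Allylic oxidation with SeO2 (ene reaction, then [2,3]-sigmatropic shift) attacks the (E)-methyl group of the electron-richer C6=C7 alkene remote from the acetate, and MnO2 then takes the allylic alcohol to the (E)-enal without touching the allylic acetate.

Step 2
Reactants: 3 (2Z,6E)-3,7-dimethyl-8-oxoocta-2,6-dien-1-yl acetate
Product: 5 (2Z)-3,7-dimethyl-8-oxooct-2-en-1-yl acetate (racemic at C7), via silyl enol ether 4 (not isolated)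
Conditions: [(Ph3P)CuH]6 (cat.), PhMe2SiH, toluene, rt; then 1 M HCl, THF, 0 °C
Reagents that add atoms: none
Why: CuH-catalysed conjugate reduction (1,4-hydrosilylation) is selective for the enal over the isolated trisubstituted alkene and the allylic acetate; the new α-stereocentre forms racemic and is erased at the enolisation of step 6.

Step 3
Reactants: 5 (2Z)-3,7-dimethyl-8-oxooct-2-en-1-yl acetate
Product: 6 (6Z)-8-acetoxy-2,6-dimethyloct-6-enoic acid
Conditions: NaClO2, NaH2PO4, 2-methyl-2-butene, t-BuOH–H2O, 0 °C → rt
Reagents that add atoms: sodium chlorite, [Na+].[O-]Cl=O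
Why: Pinnick oxidation converts the aldehyde to the acid while 2-methyl-2-butene traps HOCl and so spares the trisubstituted alkene.

Step 4
Reactants: 6 (6Z)-8-acetoxy-2,6-dimethyloct-6-enoic acid
Product: 7 (6Z)-8-hydroxy-2,6-dimethyloct-6-enoic acid
Conditions: K2CO3, MeOH, rt; then cold aq. KHSO4 to pH 4
Reagents that add atoms: none
Why: Base-mediated transesterification with methanol removes the primary allylic acetate while the carboxylate is inert, and the mild acidification avoids ionisation of the neryl-type alcohol.

Step 5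
Reactants: 7 (6Z)-8-hydroxy-2,6-dimethyloct-6-enoic acid
Product: 9 (7Z)-3,7-dimethyloxacyclonon-7-en-2-one (racemic at C3), via mixed anhydride 8 (not isolated)
Conditions: 2,4,6-Cl3C6H2COCl, Et3N, THF, rt; then slow addition to DMAP, toluene, 90 °C, high dilution
Reagents that add atoms: none
Why: Yamaguchi macrolactonisation: the mixed anhydride acylates DMAP and the acylpyridinium ion is captured by the allylic hydroxyl, the (Z)-alkene holding both chain ends on one side so that the nine-membered ring should close under high dilution.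

Step 6
Reactants: 9 (7Z)-3,7-dimethyloxacyclonon-7-en-2-one
Product: 12 (1R,2R)-2-ethenyl-1,2-dimethylcyclopentane-1-carboxylic acid, via boron ketene acetal 10 (not isolated), via acyloxyborane 11 (not isolated)
Conditions: (S,S)-2-bromo-4,5-diphenyl-1,3-bis[3,5-bis(trifluoromethyl)phenylsulfonyl]-1,3,2-diazaborolidine [from the (S,S)-bis-sulfonamide and BBr3, CH2Cl2, volatiles removed], Et3N, CH2Cl2, −78 °C, then −20 °C → rt; aqueous work-up (bis-sulfonamide recovered)
Reagents that add atoms: none
Why: Proposed new method: the bromoborane binds the lactone carbonyl and Et3N removes the C7a proton (either C3 epimer of 9 serves), so that a boron ketene acetal C7a=C7(OB)–O forms inside the ring with ring carbon C1 and ring oxygen cis, and its [3,3] shift of the Ireland–Claisen type makes C7a–C3a, breaks C5–O and turns C4=C3a into the vinyl group C4=C5. The closest known reactions are the silyl ketene acetal Claisen ring contraction of unsaturated medium-ring lactones to cis-2-alkenylcycloalkanecarboxylic acids and the enantioselective Claisen rearrangement of acyclic allyl ester boron enolates carrying this diazaborolidine; neither has been run with two fully substituted termini. The cyclopentane (C7a, C1, C2, C3, C3a) closes by transannular bond formation across the nine-membered ring, the six-atom pericyclic array being bridged by the three-carbon tether C1–C2–C3. This tether joins the two inward substituents of the termini, which is possible only in a boat-shaped array, and that places carboxyl and vinyl cis and so fixes the relative configuration of C7a and C3a. The absolute configuration of both centres has to come from the C2-symmetric sulfonamide ligand on boron, which shields one face of the ketene acetal and thereby selects one of the two enantiomeric boats. The step needs this facial selectivity and a rearrangement that outruns decay of the boron enolate; relief of medium-ring strain and the exchange of a C–O for a C–C bond are counted on to drive a bond between two quaternary carbons.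

Step 7
Reactants: 12 (1R,2R)-2-ethenyl-1,2-dimethylcyclopentane-1-carboxylic acid
Product: 15 (4aR,7aR)-4a,7a-dimethylhexahydrocyclopenta[c]pyran-1(3H)-one, via bis-borylated adduct 13 (not isolated), via hydroxy acid 14 (not isolated)
Conditions: 9-BBN (2.5 equiv), THF, 0 → 60 °C; NaOH, H2O2, 0 °C → rt; HCl to pH 2, then TsOH (cat.), toluene, rt
Reagents that add atoms: hydrogen peroxide, OO
Why: Hydroboration–oxidation: 9-BBN first ties up the acid as an acyloxyborane without reducing it and then adds anti-Markovnikov to the vinyl group, and the hydroxy acid lactonises because carboxyl and hydroxyethyl arm are cis on the cyclopentane; no stereocentre is touched.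

Step 8
Reactants: 16 3-methylbutane-1,3-diol
Product: 17 4-iodo-2-methylbutan-2-ol
Conditions: I2, PPh3, imidazole, CH2Cl2, 0 °C
Reagents that add atoms: iodine, II
Why: Appel-type iodination is selective for the primary hydroxyl because the tertiary one is too hindered to form the alkoxyphosphonium ion.

Step 9
Reactants: 17 4-iodo-2-methylbutan-2-ol
Product: 18 triethyl[(4-iodo-2-methylbutan-2-yl)oxy]silane
Conditions: Et3SiOTf, 2,6-lutidine, CH2Cl2, −78 → 0 °C
Reagents that add atoms: triethylsilyl trifluoromethanesulfonate, CC[Si](CC)(CC)OS(=O)(=O)C(F)(F)F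
Why: Silylation with a silyl triflate and a hindered pyridine base is the standard protection of a tertiary alcohol.

Step 10
Reactants: 18 triethyl[(4-iodo-2-methylbutan-2-yl)oxy]silane; 15 (4aR,7aR)-4a,7a-dimethylhexahydrocyclopenta[c]pyran-1(3H)-one
Product: 21 1-[(1R,2R)-2-(2-hydroxyethyl)-1,2-dimethylcyclopentyl]-4-methyl-4-[(triethylsilyl)oxy]pentan-1-one (in equilibrium with its cyclic hemiketal), via alkyllithium 19 (not isolated), via lithium lactolate 20 (not isolated)
Conditions: 18, t-BuLi (2.0 equiv), Et2O–pentane, −78 °C; then 15, Et2O, −78 → −40 °C; sat. NH4Cl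
Reagents that add atoms: none
Why: Iodine–lithium exchange gives a primary alkyllithium that adds once to the δ-lactone (nucleophilic acyl addition), since the lithium lactolate resists collapse and the α-quaternary ketone resists a second addition, and the low temperature suppresses retro-Brook migration of silicon from oxygen to carbon.

Step 11
Reactants: 21 1-[(1R,2R)-2-(2-hydroxyethyl)-1,2-dimethylcyclopentyl]-4-methyl-4-[(triethylsilyl)oxy]pentan-1-one
Product: 22 2-[(1R,2R)-1,2-dimethyl-2-{4-methyl-4-[(triethylsilyl)oxy]pentanoyl}cyclopentyl]acetic acid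
Conditions: TEMPO (cat.), PhI(OAc)2, MeCN–H2O, rt
Reagents that add atoms: water, O
Why: TEMPO/PhI(OAc)2 oxidation in the presence of water takes the primary alcohol of the open form through the aldehyde hydrate to the acid, while the tertiary hemiketal cannot be oxidised and drains into the open form.

Step 12
Reactants: 22 2-[(1R,2R)-1,2-dimethyl-2-{4-methyl-4-[(triethylsilyl)oxy]pentanoyl}cyclopentyl]acetic acid
Product: 23 methyl 2-[(1R,2R)-1,2-dimethyl-2-{4-methyl-4-[(triethylsilyl)oxy]pentanoyl}cyclopentyl]acetate
Conditions: Me3SiCHN2, MeOH–toluene, 0 °C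
Reagents that add atoms: trimethylsilyldiazomethane, C[Si](C)(C)C=[N+]=[N-]
Why: Methyl esterification with trimethylsilyldiazomethane is neutral and leaves ketone and silyl ether untouched.

Step 13
Reactants: 23 methyl 2-[(1R,2R)-1,2-dimethyl-2-{4-methyl-4-[(triethylsilyl)oxy]pentanoyl}cyclopentyl]acetate
Product: 24 (3aR,7aR)-3a,7a-dimethyl-6-{2-methyl-2-[(triethylsilyl)oxy]propyl}hexahydroindane-5,7-dione (C6 epimers and enol forms)
Conditions: KOt-Bu, THF, 0 °C → rt; then cold 1 M HCl to pH 4
Reagents that add atoms: none
Why: Intramolecular Claisen (Dieckmann-type) condensation: only the C6 enolate of the ketone can reach the ester in a six-membered closure (the C4 ester enolate would have to close a four-membered ring), and the product is drained as its stable dione enolate.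

Step 14
Reactants: 24 (3aR,7aR)-3a,7a-dimethyl-6-{2-methyl-2-[(triethylsilyl)oxy]propyl}hexahydroindane-5,7-dione
Product: 25 (3aR,7aR)-3a,7a-dimethyl-6-{2-methyl-2-[(triethylsilyl)oxy]propyl}-7-oxo-2,3,3a,4,7,7a-hexahydro-1H-inden-5-yl trifluoromethanesulfonate
Conditions: Tf2O, Et3N, CH2Cl2, −78 °C
Reagents that add atoms: trifluoromethanesulfonic anhydride, O=S(=O)(OS(=O)(=O)C(F)(F)F)C(F)(F)F
Why: O-sulfonylation of the dione enolate (enol triflate formation) should take place at the C5 oxygen because the C7 oxygen is shielded by the adjacent quaternary C7a.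

Step 15
Reactants: 25 (3aR,7aR)-3a,7a-dimethyl-6-{2-methyl-2-[(triethylsilyl)oxy]propyl}-7-oxo-2,3,3a,4,7,7a-hexahydro-1H-inden-5-yl trifluoromethanesulfonate
Product: 26 (3aR,7aR)-3a,7a-dimethyl-6-{2-methyl-2-[(triethylsilyl)oxy]propyl}-5-(trimethylstannyl)-1,2,3,3a,4,7a-hexahydro-7H-inden-7-one
Conditions: Me3SnSnMe3, Pd(PPh3)4 (cat.), LiCl, THF, 65 °C
Reagents that add atoms: hexamethylditin, C[Sn](C)(C)[Sn](C)(C)C
Why: Pd-catalysed stannylation of an enol triflate with a ditin (Stille-type coupling) turns the C5 electrophile into a C5 nucleophile under neutral conditions.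

Step 16
Reactants: 27 4-methoxy-2-methylphenol; 28 allyl bromide
Product: 29 4-methoxy-2-methyl-1-(prop-2-en-1-yloxy)benzene
Conditions: K2CO3, acetone, reflux
Reagents that add atoms: none
Why: Williamson ether synthesis of the phenoxide with a reactive allylic bromide.

Step 17
Reactants: 29 4-methoxy-2-methyl-1-(prop-2-en-1-yloxy)benzene
Product: 30 4-methoxy-2-methyl-6-(prop-2-en-1-yl)phenol
Conditions: PhNEt2, 190 °C
Reagents that add atoms: none
Why: Aromatic Claisen rearrangement delivers the allyl group to the only free ortho position, the other ortho position carrying the methyl and the para position the methoxy group.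

Step 18
Reactants: 30 4-methoxy-2-methyl-6-(prop-2-en-1-yl)phenol
Product: 31 tert-butyl[4-methoxy-2-methyl-6-(prop-2-en-1-yl)phenoxy]dimethylsilane
Conditions: t-BuMe2SiCl, imidazole, DMF, rt
Reagents that add atoms: tert-butyldimethylsilyl chloride, CC(C)(C)[Si](C)(C)Cl
Why: Silylation protects the phenol from the bromination of step 21 and from O-allylation by the (η3-allyl)Pd intermediate of step 22.

Step 19
Reactants: 31 tert-butyl[4-methoxy-2-methyl-6-(prop-2-en-1-yl)phenoxy]dimethylsilane; 32 methacrolein
Product: 33 (2E)-4-{2-[(tert-butyldimethylsilyl)oxy]-5-methoxy-3-methylphenyl}-2-methylbut-2-enal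
Conditions: methacrolein (excess), second-generation Grubbs catalyst RuCl2(=CHPh)(H2IMes)(PCy3) (cat.), 1,4-benzoquinone (cat.), CH2Cl2, 40 °C
Reagents that add atoms: none
Why: Olefin cross-metathesis of a terminal alkene with methacrolein forms the trisubstituted enal under thermodynamic control, so the (E)-isomer with formyl trans to the benzylic CH2 is expected, and benzoquinone suppresses migration of the allyl double bond.

Step 20
Reactants: 33 (2E)-4-{2-[(tert-butyldimethylsilyl)oxy]-5-methoxy-3-methylphenyl}-2-methylbut-2-enal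
Product: 34 (2E)-4-{2-[(tert-butyldimethylsilyl)oxy]-5-methoxy-3-methylphenyl}-2-methylbut-2-en-1-ol
Conditions: i-Bu2AlH, CH2Cl2, −78 °C; Rochelle salt work-up
Reagents that add atoms: none
Why: 1,2-Reduction of the enal with i-Bu2AlH gives the allylic alcohol without change of alkene geometry and without touching the aryl silyl ether.

Step 21
Reactants: 34 (2E)-4-{2-[(tert-butyldimethylsilyl)oxy]-5-methoxy-3-methylphenyl}-2-methylbut-2-en-1-ol
Product: 35 {2-[(2E)-4-bromo-3-methylbut-2-en-1-yl]-4-methoxy-6-methylphenoxy}(tert-butyl)dimethylsilane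
Conditions: CBr4, PPh3, CH2Cl2, 0 °C
Reagents that add atoms: carbon tetrabromide, BrC(Br)(Br)Br
Why: Appel bromination converts the primary allylic alcohol to the bromide by SN2 displacement and keeps the (E)-alkene in place.

Step 22
Reactants: 26 (3aR,7aR)-3a,7a-dimethyl-6-{2-methyl-2-[(triethylsilyl)oxy]propyl}-5-(trimethylstannyl)-1,2,3,3a,4,7a-hexahydro-7H-inden-7-one; 35 {2-[(2E)-4-bromo-3-methylbut-2-en-1-yl]-4-methoxy-6-methylphenoxy}(tert-butyl)dimethylsilane
Product: 36 bis-silyl ether of the target (aryl O–SiMe2t-Bu and tertiary O–SiEt3)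
Conditions: Pd2(dba)3 (cat.), P(2-furyl)3, CuI (cat.), NMP, rt → 40 °C
Reagents that add atoms: none
Why: Stille coupling of an allylic bromide with an alkenylstannane: oxidative addition gives the syn (η3-allyl)Pd intermediate directly from the (E)-bromide, and bond formation at its unsubstituted CH2 terminus with the bulky C5 alkenyl group should keep regiochemistry and (E)-geometry, while the neutral conditions spare the base-sensitive skipped dienone.

Step 23
Reactants: 36 bis-silyl ether of the target
Product: 37 CNP0158008.2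
Conditions: Bu4NF, AcOH (1:1), THF, 0 °C → rt
Reagents that add atoms: none
Why: Fluoride-mediated desilylation removes the aryl tert-butyldimethylsilyl and the tertiary triethylsilyl ether, and the acetic acid buffer guards against base-induced migration of the side-chain alkene into conjugation without being acidic enough to close the phenol onto that alkene as a chroman.

**Compound list**
1 | neryl acetate, (2Z)-3,7-dimethylocta-2,6-dien-1-yl acetate | CC(C)=CCC/C(C)=C\COC(C)=O | starting material
2 | (2Z,6E)-8-hydroxy-3,7-dimethylocta-2,6-dien-1-yl acetate (not isolated) | OC/C(C)=C/CC/C(C)=C\COC(C)=O | intermediate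
3 | (2Z,6E)-3,7-dimethyl-8-oxoocta-2,6-dien-1-yl acetate | O=C/C(C)=C/CC/C(C)=C\COC(C)=O | intermediate
4 | (2Z)-8-{[dimethyl(phenyl)silyl]oxy}-3,7-dimethylocta-2,7-dien-1-yl acetate, enol ether of mixed geometry (not isolated) | C[Si](C)(OC=C(C)CCC/C(C)=C\COC(C)=O)c1ccccc1 | intermediate
5 | (2Z)-3,7-dimethyl-8-oxooct-2-en-1-yl acetate, racemic at C7 | O=CC(C)CCC/C(C)=C\COC(C)=O | intermediate
6 | (6Z)-8-acetoxy-2,6-dimethyloct-6-enoic acid, racemic | OC(=O)C(C)CCC/C(C)=C\COC(C)=O | intermediate
7 | (6Z)-8-hydroxy-2,6-dimethyloct-6-enoic acid, racemic | OC(=O)C(C)CCC/C(C)=C\CO | intermediate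
8 | mixed anhydride of 7 with 2,4,6-trichlorobenzoic acid (not isolated) | CC(CCC/C(C)=C\CO)C(=O)OC(=O)c1c(Cl)cc(Cl)cc1Cl | intermediate
9 | (7Z)-3,7-dimethyloxacyclonon-7-en-2-one, racemic at C3 | CC1CCC/C(C)=C\COC1=O | intermediate
10 | boron ketene acetal of 9: O-bound (4S,5S)-4,5-diphenyl-1,3-bis[3,5-bis(trifluoromethyl)phenylsulfonyl]-1,3,2-diazaborolidin-2-yl group, ring carbon C1 and ring oxygen cis on C7a=C7, (Z)-C3a=C4 retained (not isolated) | C/C1=C(\OB2N(S(=O)(=O)c3cc(cc(c3)C(F)(F)F)C(F)(F)F)[C@@H](c3ccccc3)[C@H](c3ccccc3)N2S(=O)(=O)c2cc(cc(c2)C(F)(F)F)C(F)(F)F)OC/C=C(C)\CCC1 | intermediate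
11 | acyloxyborane: carboxylate of 12 bound to the same (4S,5S)-diazaborolidine boron (not isolated) | O=C(OB1N(S(=O)(=O)c2cc(cc(c2)C(F)(F)F)C(F)(F)F)[C@@H](c2ccccc2)[C@H](c2ccccc2)N1S(=O)(=O)c1cc(cc(c1)C(F)(F)F)C(F)(F)F)[C@]1(C)CCC[C@]1(C)C=C | intermediate
12 | (1R,2R)-2-ethenyl-1,2-dimethylcyclopentane-1-carboxylic acid (carboxyl and vinyl cis) | OC(=O)[C@]1(C)CCC[C@]1(C)C=C | intermediate
13 | adduct of 12 with two 9-BBN units, carboxyl O–B and terminal C–B (not isolated) | O=C(OB1C2CCCC1CCC2)[C@]1(C)CCC[C@]1(C)CCB1C2CCCC1CCC2 | intermediate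
14 | (1R,2R)-2-(2-hydroxyethyl)-1,2-dimethylcyclopentane-1-carboxylic acid (not isolated) | OC(=O)[C@]1(C)CCC[C@]1(C)CCO | intermediate
15 | (4aR,7aR)-4a,7a-dimethylhexahydrocyclopenta[c]pyran-1(3H)-one, cis-fused δ-lactone | O1C(=O)[C@]2(C)CCC[C@]2(C)CC1 | intermediate
16 | 3-methylbutane-1,3-diol | CC(C)(O)CCO | starting material
17 | 4-iodo-2-methylbutan-2-ol | CC(C)(O)CCI | intermediate
18 | triethyl[(4-iodo-2-methylbutan-2-yl)oxy]silane | CC[Si](CC)(CC)OC(C)(C)CCI | intermediate
19 | {3-methyl-3-[(triethylsilyl)oxy]butyl}lithium (not isolated) | [Li]CCC(C)(C)O[Si](CC)(CC)CC | intermediate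
20 | lithium lactolate from 15 and 19, mixture at the hemiketal carbon (not isolated) | O1C(O[Li])(CCC(C)(C)O[Si](CC)(CC)CC)[C@]2(C)CCC[C@]2(C)CC1 | intermediate
21 | 1-[(1R,2R)-2-(2-hydroxyethyl)-1,2-dimethylcyclopentyl]-4-methyl-4-[(triethylsilyl)oxy]pentan-1-one | CC[Si](CC)(CC)OC(C)(C)CCC(=O)[C@]1(C)CCC[C@]1(C)CCO | intermediate
22 | 2-[(1R,2R)-1,2-dimethyl-2-{4-methyl-4-[(triethylsilyl)oxy]pentanoyl}cyclopentyl]acetic acid | CC[Si](CC)(CC)OC(C)(C)CCC(=O)[C@]1(C)CCC[C@]1(C)CC(O)=O | intermediate
23 | methyl 2-[(1R,2R)-1,2-dimethyl-2-{4-methyl-4-[(triethylsilyl)oxy]pentanoyl}cyclopentyl]acetate | CC[Si](CC)(CC)OC(C)(C)CCC(=O)[C@]1(C)CCC[C@]1(C)CC(=O)OC | intermediate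
24 | (3aR,7aR)-3a,7a-dimethyl-6-{2-methyl-2-[(triethylsilyl)oxy]propyl}hexahydroindane-5,7-dione, C6 epimers and enol forms | O=C1C(CC(C)(C)O[Si](CC)(CC)CC)C(=O)[C@]2(C)CCC[C@]2(C)C1 | intermediate
25 | C5 enol triflate: (3aR,7aR)-3a,7a-dimethyl-6-{2-methyl-2-[(triethylsilyl)oxy]propyl}-7-oxo-2,3,3a,4,7,7a-hexahydro-1H-inden-5-yl trifluoromethanesulfonate | FC(F)(F)S(=O)(=O)OC1=C(CC(C)(C)O[Si](CC)(CC)CC)C(=O)[C@]2(C)CCC[C@]2(C)C1 | intermediate
26 | C5 stannane: (3aR,7aR)-3a,7a-dimethyl-6-{2-methyl-2-[(triethylsilyl)oxy]propyl}-5-(trimethylstannyl)-1,2,3,3a,4,7a-hexahydro-7H-inden-7-one | C[Sn](C)(C)C1=C(CC(C)(C)O[Si](CC)(CC)CC)C(=O)[C@]2(C)CCC[C@]2(C)C1 | intermediate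
27 | 4-methoxy-2-methylphenol | COc1ccc(O)c(C)c1 | starting material
28 | allyl bromide, 3-bromoprop-1-ene | C=CCBr | starting material
29 | 4-methoxy-2-methyl-1-(prop-2-en-1-yloxy)benzene | COc1ccc(OCC=C)c(C)c1 | intermediate
30 | 4-methoxy-2-methyl-6-(prop-2-en-1-yl)phenol | COc1cc(C)c(O)c(CC=C)c1 | intermediate
31 | tert-butyl[4-methoxy-2-methyl-6-(prop-2-en-1-yl)phenoxy]dimethylsilane | COc1cc(C)c(O[Si](C)(C)C(C)(C)C)c(CC=C)c1 | intermediate
32 | methacrolein, 2-methylprop-2-enal | CC(=C)C=O | starting material
33 | (2E)-4-{2-[(tert-butyldimethylsilyl)oxy]-5-methoxy-3-methylphenyl}-2-methylbut-2-enal | COc1cc(C)c(O[Si](C)(C)C(C)(C)C)c(C/C=C(\C)C=O)c1 | intermediate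
34 | (2E)-4-{2-[(tert-butyldimethylsilyl)oxy]-5-methoxy-3-methylphenyl}-2-methylbut-2-en-1-ol | COc1cc(C)c(O[Si](C)(C)C(C)(C)C)c(C/C=C(\C)CO)c1 | intermediate
35 | {2-[(2E)-4-bromo-3-methylbut-2-en-1-yl]-4-methoxy-6-methylphenoxy}(tert-butyl)dimethylsilane | COc1cc(C)c(O[Si](C)(C)C(C)(C)C)c(C/C=C(\C)CBr)c1 | intermediate
36 | bis-silyl ether of the target: (3aR,7aR)-5-[(2E)-4-{2-[(tert-butyldimethylsilyl)oxy]-5-methoxy-3-methylphenyl}-2-methylbut-2-en-1-yl]-3a,7a-dimethyl-6-{2-methyl-2-[(triethylsilyl)oxy]propyl}-1,2,3,3a,4,7a-hexahydro-7H-inden-7-one | COc1cc(C)c(O[Si](C)(C)C(C)(C)C)c(C/C=C(\C)CC2=C(CC(C)(C)O[Si](CC)(CC)CC)C(=O)[C@]3(C)CCC[C@]3(C)C2)c1 | intermediate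
37 | CNP0158008.2: (3aR,7aR)-5-[(2E)-4-(2-hydroxy-5-methoxy-3-methylphenyl)-2-methylbut-2-en-1-yl]-6-(2-hydroxy-2-methylpropyl)-3a,7a-dimethyl-1,2,3,3a,4,7a-hexahydro-7H-inden-7-one | COc1cc(C)c(O)c(C/C=C(\C)CC2=C(CC(C)(C)O)C(=O)[C@]3(C)CCC[C@]3(C)C2)c1 | target

**Step count**
Total: 23 steps (15 on the main line, 2 for the C6 fragment, 6 for the arene fragment).
Longest linear sequence: 15 steps from neryl acetate (steps 1–7, 10–15, 22, 23).

**Steps most likely to fail**

Step 6 (carries the label). Enolisation of the lactone may stall, the boron ketene acetal may decay before the crowded C7a–C3a bond forms, or the ligand may discriminate poorly between the two faces. Fallback by known chemistry, from lactone 9 back to acid 12: LiN(SiMe3)2 and t-BuMe2SiCl/HMPA in THF at −78 °C should give the tert-butyldimethylsilyl ketene acetal F1, which survives prolonged heating. In toluene at 110 °C the silyl ketene acetal Claisen ring contraction, the established non-enantioselective form of this reaction for unsaturated medium-ring lactones with the same tether-enforced boat, should lead to the silyl ester F2 of the racemic cis acid. Mild hydrolysis (K2CO3, MeOH–H2O, then acid) would give the racemic acid F3. This is resolved by crystallisation of its 1-phenylethylammonium salt F4 (with the amine enantiomer that delivers 12 as the less soluble diastereomeric salt), and acidification returns 12.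

Step 5. Intermolecular acylation (diolide and oligomers) may outrun closure of the strained nine-membered ring. Fallback from hydroxy acid 7 back to lactone 9: Mitsunobu macrolactonisation (PPh3, DIAD, toluene–THF, slow addition at high dilution, 0 °C → rt) activates the allylic hydroxyl instead of the carboxyl, so the ring is closed by SN2 attack of the carboxylate on C5 and not by acyl transfer; this fallback makes no new compound (F0).

Step 22. Transmetalation from the hindered, electron-poor alkenylstannane may be slow, which would let the (η3-allyl)Pd intermediate isomerise or homocouple and the skipped alkene drift into conjugation. Fallback from bromide 35 and triflate 25 to 36, bypassing stannane 26: Bu3SnLi (THF, −78 °C) displaces the bromide of 35 to give the allylstannane F5, which transmetalates fast. Stille coupling of F5 with enol triflate 25 [Pd(PPh3)4, LiCl, THF, 60 °C] would then join C5 to the CH2 terminus with the roles of nucleophile and electrophile exchanged; any product of allylic transposition or (Z)-isomer would have to be separated at this stage.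

**Further compounds**
F1 | step 6 | tert-butyldimethylsilyl ketene acetal of lactone 9 (ring carbon and ring oxygen cis) | C/C1=C(\O[Si](C)(C)C(C)(C)C)OC/C=C(C)\CCC1
F2 | step 6 | tert-butyldimethylsilyl cis-2-ethenyl-1,2-dimethylcyclopentane-1-carboxylate, racemate (both enantiomers written) | CC(C)(C)[Si](C)(C)OC(=O)[C@]1(C)CCC[C@]1(C)C=C.CC(C)(C)[Si](C)(C)OC(=O)[C@@]1(C)CCC[C@@]1(C)C=C
F3 | step 6 | cis-2-ethenyl-1,2-dimethylcyclopentane-1-carboxylic acid, racemate (both enantiomers written) | OC(=O)[C@]1(C)CCC[C@]1(C)C=C.OC(=O)[C@@]1(C)CCC[C@@]1(C)C=C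
F4 | step 6 | 1-phenylethylammonium (1R,2R)-2-ethenyl-1,2-dimethylcyclopentane-1-carboxylate (one enantiomer of the amine, its configuration not encoded in the SMILES) | CC([NH3+])c1ccccc1.[O-]C(=O)[C@]1(C)CCC[C@]1(C)C=C
F0 | step 5 | none | none
F5 | step 22 | tributyl{(2E)-4-{2-[(tert-butyldimethylsilyl)oxy]-5-methoxy-3-methylphenyl}-2-methylbut-2-en-1-yl}stannane | CCCC[Sn](CCCC)(CCCC)C/C(C)=C/Cc1cc(OC)cc(C)c1O[Si](C)(C)C(C)(C)C
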